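## Retrosynthetic overview

1. Polyketide numbering is used: C1 = pyrone C=O, C7 = hemiketal carbon, C9 = chromanone C=O, C10–C15 = arene carbons, C15 carries the 3-methylbutyl group.
2. Arene first, by a polyketide-type aldol: dioxinone 1 + acetyl chloride 2 → keto-dioxinone 3; + 4-methylpentanoyl chloride 4 → diketo-dioxinone 5 (masked 3,5,7-triketo acid) → C10→C15 aldol/dehydration → resorcylate acetonide 6.
3. The pyrone is taken intact as the triketide lactone 7; Weinreb amide 8 extends it to the tetraketide 9 (C1–C8).
4. C8–C9 Claisen (trianion of 9 + 6) gives the open 2-hydroxyaryl 1,3-diketone 10; the hemiketal ring closes last and spontaneously (C11–OH onto C7=O) to racemate 11.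
5. C2 is fixed afterwards on the labile hemiketal: dynamic crystallisation with amine 12 as salt 13, then salt break to 14.

Assumption: C2 is a hemiketal carbon that epimerises in solution by ring–chain tautomerism through 10 but is fixed in the crystal; 14 is therefore isolated and stored as a crystalline solid, and its solutions are kept cold and neutral.

## Route

Step 1
Reactants: 1 2,2,6-trimethyl-4H-1,3-dioxin-4-one; 2 acetyl chloride
Product: 3 2,2-dimethyl-6-(2-oxopropyl)-4H-1,3-dioxin-4-one
Conditions: 1 (2 equiv), LiHMDS (2 equiv), THF, −78 °C, 1 h; 2 (1 equiv), −78 → −20 °C; 1 M HCl (excess 1 recovered)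
Reagents that add atoms: acetyl chloride (2), CC(Cl)=O
Why: Crossed Claisen C-acylation of the lithium dienolate of the vinylogous ester at its γ-(exocyclic) carbon, the second equivalent of dienolate deprotonating the more acidic product so that it is not acylated again; no stereocentre is formed.

Step 2
Reactants: 3 2,2-dimethyl-6-(2-oxopropyl)-4H-1,3-dioxin-4-one; 4 4-methylpentanoyl chloride
Product: 6 7-hydroxy-2,2-dimethyl-5-(3-methylbutyl)-4H-1,3-benzodioxin-4-one, via diketo-dioxinone 5 (not isolated)
Conditions: 3 (1.6 equiv), LDA (3.3 equiv), THF, −78 °C, 1 h; 4 (1.0 equiv), −78 °C, 2 h; AcOH; crude 5, Et3N (2 equiv), CH2Cl2, rt, 16 h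
Reagents that add atoms: 4-methylpentanoyl chloride (4), CC(C)CCC(Cl)=O
Why: Hauser–Harris Claisen acylation of the 1,3-dicarbonyl dianion at its terminal carbanion gives the masked triketo acid 5, and Et3N then drives the biomimetic intramolecular aldol condensation (dioxinone C5 = chain C10 onto the C15 ketone), dehydration and enolisation to the arene, the established cyclisation mode of diketo-dioxinones; no stereocentre is formed.

Step 3
Reactants: 7 4-hydroxy-6-methyl-2H-pyran-2-one (triacetic acid lactone); 8 N-methoxy-N-methylacetamide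
Product: 9 4-hydroxy-6-(2-oxopropyl)-2H-pyran-2-one
Conditions: LDA (2.1 equiv), THF/DMPU, −78 → 0 °C; 8 (1.05 equiv), −78 → 0 °C; 1 M HCl to pH 3, 0 °C
Reagents that add atoms: N-methoxy-N-methylacetamide (8), CON(C)C(C)=O
Why: The O,C-dianion of 7 reacts at the 6-methyl carbanion (formed last, most nucleophilic) in a Weinreb ketone synthesis, the chelated tetrahedral intermediate preventing proton transfer from the product and over-addition; no stereocentre is formed.

Step 4
Reactants: 9 4-hydroxy-6-(2-oxopropyl)-2H-pyran-2-one; 6 7-hydroxy-2,2-dimethyl-5-(3-methylbutyl)-4H-1,3-benzodioxin-4-one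
Product: 11 rac-2,7-dihydroxy-2-[(4-hydroxy-2-oxo-2H-pyran-6-yl)methyl]-5-(3-methylbutyl)-2,3-dihydro-4H-chromen-4-one, via open-chain diketone 10 (not isolated)
Conditions: 9 (2.2 equiv), LDA (6.7 equiv), THF/DMPU, −78 → −20 °C; lithium phenoxide of 6 (6 + LiHMDS, 1.0 equiv, THF), −78 → 0 °C, 3 h; AcOH (excess), −78 °C, then pH 5 buffer; crystallise from EtOAc/heptane
Reagents that add atoms: none
Why: Hauser–Harris polyanion Claisen condensation in which the trianion of 9 attacks through its terminal C8 carbanion the activated aryl-ester (acetonide) carbonyl of 6 with loss of acetone and the C11 phenoxide (the second equivalent of trianion takes up the new acidic proton), after which neutral 10 closes spontaneously by addition of the C11–OH to the C7 ketone as in the non-enzymatic last step of the biosynthesis; C2 is formed racemic, and strong acid is avoided to prevent dehydration to the chromone.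

Step 5
Reactants: 11 rac-2,7-dihydroxy-2-[(4-hydroxy-2-oxo-2H-pyran-6-yl)methyl]-5-(3-methylbutyl)-2,3-dihydro-4H-chromen-4-one; 12 N,N-dimethyl-1-phenylethanamine
Product: 13 N,N-dimethyl-1-phenylethanaminium 6-{[(2R)-2,7-dihydroxy-5-(3-methylbutyl)-4-oxo-3,4-dihydro-2H-chromen-2-yl]methyl}-2-oxo-2H-pyran-4-olate
Conditions: 12 (1.05 equiv; amine enantiomer chosen to deposit the (2R) salt), i-PrOAc/MeCN 9:1, 35 °C, seeded slurry, 48–72 h; cool to 0 °C; filter
Reagents that add atoms: N,N-dimethyl-1-phenylethanamine (12), CC(N(C)C)c1ccccc1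
Why: Proposed new method: the C2 hemiketal epimerises in solution through the achiral open diketone 10 (ring–chain tautomerism, catalysed by the ammonium pyronate buffer) while the pyronate (pKa about 5) forms diastereomeric salts with the homochiral tertiary amine, so with the required enantiomer of 12 the less soluble (2R) salt crystallises and the other epimer drains into it, which sets C2 as R; the closest known reaction type is the crystallisation-induced diastereomer transformation of epimerisable acids and lactols as amine salts, and a tertiary amine is chosen so that no enaminone can form with the 1,3-diketone.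

Step 6
Reactants: 13 N,N-dimethyl-1-phenylethanaminium 6-{[(2R)-2,7-dihydroxy-5-(3-methylbutyl)-4-oxo-3,4-dihydro-2H-chromen-2-yl]methyl}-2-oxo-2H-pyran-4-olate
Product: 14 (2R)-2,7-dihydroxy-2-[(4-hydroxy-2-oxo-2H-pyran-6-yl)methyl]-5-(3-methylbutyl)-2,3-dihydro-4H-chromen-4-one
Conditions: EtOAc / 0.2 M aq. HCl (1.05 equiv), 0 °C, 5 min; dry (Na2SO4); concentrate below 10 °C; crystallise EtOAc/heptane, −20 °C; aqueous phase + NaOH to recover 12
Reagents that add atoms: none
Why: Simple proton transfer (salt break) from the mineral acid to the pyronate, in which no bond at C2 is made or broken and the cold, brief, two-phase contact keeps ring opening (epimerisation) and dehydration slower than isolation, so the R configuration set in step 5 is retained.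

## Compound list

1 | 2,2,6-trimethyl-4H-1,3-dioxin-4-one | CC1=CC(=O)OC(C)(C)O1 | starting material
2 | acetyl chloride | CC(Cl)=O | starting material
3 | 2,2-dimethyl-6-(2-oxopropyl)-4H-1,3-dioxin-4-one | CC(=O)CC1=CC(=O)OC(C)(C)O1 | intermediate
4 | 4-methylpentanoyl chloride | CC(C)CCC(Cl)=O | starting material
5 | 2,2-dimethyl-6-(7-methyl-2,4-dioxooctyl)-4H-1,3-dioxin-4-one | CC(C)CCC(=O)CC(=O)CC1=CC(=O)OC(C)(C)O1 | intermediate (not isolated)
6 | 7-hydroxy-2,2-dimethyl-5-(3-methylbutyl)-4H-1,3-benzodioxin-4-one | CC(C)CCc1cc(O)cc2OC(C)(C)OC(=O)c12 | intermediate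
7 | 4-hydroxy-6-methyl-2H-pyran-2-one (triacetic acid lactone) | Cc1cc(O)cc(=O)o1 | starting material
8 | N-methoxy-N-methylacetamide | CON(C)C(C)=O | starting material
9 | 4-hydroxy-6-(2-oxopropyl)-2H-pyran-2-one | CC(=O)Cc1cc(O)cc(=O)o1 | intermediate
10 | 1-[2,4-dihydroxy-6-(3-methylbutyl)phenyl]-4-(4-hydroxy-2-oxo-2H-pyran-6-yl)butane-1,3-dione | CC(C)CCc1cc(O)cc(O)c1C(=O)CC(=O)Cc1cc(O)cc(=O)o1 | intermediate (not isolated)
11 | rac-2,7-dihydroxy-2-[(4-hydroxy-2-oxo-2H-pyran-6-yl)methyl]-5-(3-methylbutyl)-2,3-dihydro-4H-chromen-4-one | CC(C)CCc1cc(O)cc2c1C(=O)CC(O)(Cc1cc(O)cc(=O)o1)O2 | intermediate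
12 | N,N-dimethyl-1-phenylethanamine (one enantiomer; the structures of 12 and 13 do not show the hand of the amine) | CC(N(C)C)c1ccccc1 | starting material
13 | N,N-dimethyl-1-phenylethanaminium salt of the (2R)-hemiketal pyron-4-olate | CC(C)CCc1cc(O)cc2c1C(=O)C[C@@](O)(Cc1cc([O-])cc(=O)o1)O2.CC([NH+](C)C)c1ccccc1 | intermediate
14 | (2R)-2,7-dihydroxy-2-[(4-hydroxy-2-oxo-2H-pyran-6-yl)methyl]-5-(3-methylbutyl)-2,3-dihydro-4H-chromen-4-one | CC(C)CCc1cc(O)cc2c1C(=O)C[C@@](O)(Cc1cc(O)cc(=O)o1)O2 | target

## Step count and risks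

Total steps: 6. Longest linear sequence: 5 (steps 1, 2, 4, 5, 6; step 3 is the only branch).

**Step 4 (most likely to fail).** The trilithio pyrone may be poorly soluble. The acetonide carbonyl of 6 is hindered by the ortho 3-methylbutyl group and deactivated by the para phenoxide. Under base, 10 can also dehydrate to the chromone or undergo a competing aldol. Fallback, setting out from 3 and 6 and coming back at 11: the pyrone is formed last from a dioxinone, whose polyanions are THF-soluble. The dianion of 3 (LDA, THF, −78 °C) is acetylated with 2 to give 2,2-dimethyl-6-(2,4-dioxopentyl)-4H-1,3-dioxin-4-one F1. Its trianion is acylated at the terminal methyl by the lithium phenoxide of 6 to give 6-{6-[2,4-dihydroxy-6-(3-methylbutyl)phenyl]-2,4,6-trioxohexyl}-2,2-dimethyl-4H-1,3-dioxin-4-one F2 (drawn open-chain). Heating F2 in toluene at 100 °C expels acetone by retro-[4+2]; the acylketene is trapped by the C5 enol oxygen to close the 4-hydroxy-2-pyrone, giving 10, which closes to 11.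

**Step 5.** The salt may not crystallise. The less soluble pairing cannot be predicted and must be found in a salt screen; both enantiomers of the amine are equally available. Slow dehydration to the chromone in the slurry is a further risk. Fallback, setting out from 11 and coming back at 14: preparative SFC on an amylose-type chiral stationary phase (CO2/MeOH, no additive, 10 °C) gives 14 directly. The unwanted (2S)-2,7-dihydroxy-2-[(4-hydroxy-2-oxo-2H-pyran-6-yl)methyl]-5-(3-methylbutyl)-2,3-dihydro-4H-chromen-4-one F3 is stirred with 5 mol % Et3N in MeCN to re-form 11 and is injected again.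

**Step 2.** The dianion acylation with an acid chloride can give O-acylation or double acylation, and 5 can cyclise to its pyrone instead of the arene. Fallback, setting out from 7 and coming back at 6: the arene is made by pyrone-to-arene rearrangement. The dianion of 7 (LDA, THF/DMPU) is acylated with methyl 4-methylpentanoate (CC(C)CCC(=O)OC) to give 4-hydroxy-6-(5-methyl-2-oxohexyl)-2H-pyran-2-one F4. Aqueous KOH at rt opens the lactone to the triketo acid, which cyclises C10→C15 to 2,4-dihydroxy-6-(3-methylbutyl)benzoic acid F5. Acetone/TFAA/TFA at rt converts F5 into 6.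

## Further compounds

F1 | step 4 | 2,2-dimethyl-6-(2,4-dioxopentyl)-4H-1,3-dioxin-4-one | CC(=O)CC(=O)CC1=CC(=O)OC(C)(C)O1
F2 | step 4 | 6-{6-[2,4-dihydroxy-6-(3-methylbutyl)phenyl]-2,4,6-trioxohexyl}-2,2-dimethyl-4H-1,3-dioxin-4-one | CC(C)CCc1cc(O)cc(O)c1C(=O)CC(=O)CC(=O)CC1=CC(=O)OC(C)(C)O1
F3 | step 5 | (2S)-2,7-dihydroxy-2-[(4-hydroxy-2-oxo-2H-pyran-6-yl)methyl]-5-(3-methylbutyl)-2,3-dihydro-4H-chromen-4-one | CC(C)CCc1cc(O)cc2c1C(=O)C[C@](O)(Cc1cc(O)cc(=O)o1)O2
F4 | step 2 | 4-hydroxy-6-(5-methyl-2-oxohexyl)-2H-pyran-2-one | CC(C)CCC(=O)Cc1cc(O)cc(=O)o1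
F5 | step 2 | 2,4-dihydroxy-6-(3-methylbutyl)benzoic acid | CC(C)CCc1cc(O)cc(O)c1C(O)=O
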